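**Retrosynthetic overview**

1. The strategy rests on ring A: a 1,3,5-trioxygenated benzene whose O1 on C8a, prenyl on C8, hydroxyl on C7, hydrogen on C6, methoxy on C5 and C4 branch on C4a map onto an alkynyl ether (C8a, C8) and a 2-methoxyvinylketene (C7, C4a, C5, C6).
2. After removal of the ring B silyl ether, the cascade of step 11 is undone: ring A (C6–C7, C7–C8) and ring C (C4a–C8a) open to diazo ketone 20, in which the alkynyl ether hangs on the C2 oxygen.
3. 20 comes from enone 18 by diazo transfer. The alkynyl ether is unmasked from an (E)-1,2-dichlorovinyl ether and prenylated while C7 is an alkoxide, because an amide or ketone at C7 would not survive KH (lactonisation) or n-BuLi (addition); C7 is therefore carried as a terminal alkene, then alcohol, aldehyde and carbinol.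
4. The single stereocentre, C2 (R), is set by asymmetric transfer hydrogenation of aryl ketone 5, made from 3-bromo-5-methoxyphenol and pent-4-enoyl chloride; no later step breaks the C2–O bond.
5. Ring order: ring B is bought; ring C closes first ([2+2]) and ring A second (6π closure), both in step 11.

Key step: step 11

Abbreviation: Ar = 3-methoxy-5-(triisopropylsilyloxy)phenyl; flavan numbering (O1, C2–C4, C4a, C5–C8, C8a) is used for the atoms of all intermediates.
Assumption: the (E)-1,2-dichlorovinyl ether is taken to be inert to 9-BBN, neutral H2O2, Dess–Martin periodinane and one equivalent of a vinyllithium at −78 °C.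

**Step 1**
Reactants: 1 3-bromo-5-methoxyphenol
Product: 2 (3-bromo-5-methoxyphenoxy)triisopropylsilane
Conditions: TIPSCl, imidazole, DMF, rt
Reagents that add atoms: triisopropylsilyl chloride, CC(C)[Si](Cl)(C(C)C)C(C)C
Why: Imidazole-promoted O-silylation of the phenol should be clean, and the bulky aryl silyl ether is expected to survive the Grignard, KH, organolithium and photochemical steps until fluoride removes it in step 12.

**Step 2**
Reactants: 2 (3-bromo-5-methoxyphenoxy)triisopropylsilane; 3 pent-4-enoyl chloride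
Product: 5 1-Ar-pent-4-en-1-one, via arylmagnesium bromide 4 (not isolated)
Conditions: Mg, THF, 50 °C; then added to 3, Fe(acac)3 (3 mol %), THF, −78 °C
Reagents that add atoms: none
Why: Iron-catalysed acylation of an aryl Grignard reagent by an acid chloride is fast at −78 °C, so the ketone should form without addition of a second aryl group and without touching the terminal alkene.

**Step 3**
Reactants: 5 1-Ar-pent-4-en-1-one
Product: 6 (1R)-1-Ar-pent-4-en-1-ol
Conditions: RuCl[(R,R)-TsDPEN](p-cymene) (1 mol %), HCO2H/Et3N (5:2), 30 °C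
Reagents that add atoms: none
Why: Noyori-type asymmetric transfer hydrogenation of an aryl alkyl ketone: with the (R,R)-TsDPEN ligand, hydride is delivered to the carbonyl face that gives the (R)-carbinol (the future C2), and the isolated alkene is not reduced.

**Step 4**
Reactants: 6 (1R)-1-Ar-pent-4-en-1-ol; 7 trichloroethylene
Product: 9 (1R)-1-Ar-1-[(E)-1,2-dichloroethenyloxy]pent-4-ene, via potassium alkoxide 8 (not isolated)
Conditions: KH, THF, 0 °C → rt; then 7, −50 °C → rt
Reagents that add atoms: none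
Why: The potassium alkoxide adds anti to dichloroacetylene, released in the flask from trichloroethylene by base, to give the (E)-1,2-dichlorovinyl ether as a base-stable mask of the alkynyl ether; the C2–O bond is not broken, so the configuration is retained.

**Step 5**
Reactants: 9 (1R)-1-Ar-1-[(E)-1,2-dichloroethenyloxy]pent-4-ene
Product: 11 (5R)-5-Ar-5-[(E)-1,2-dichloroethenyloxy]pentan-1-ol, via B-alkyl-9-borabicyclononane 10 (not isolated)
Conditions: 9-BBN, THF, 0 °C → rt; then pH 7 phosphate buffer, 30% H2O2, 0 °C → rt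
Reagents that add atoms: hydrogen peroxide, OO
Why: Anti-Markovnikov hydroboration–oxidation: 9-BBN should react only with the monosubstituted alkene and not with the chlorinated trisubstituted enol ether, and neutral peroxide oxidation spares the aryl silyl ether.

**Step 6**
Reactants: 11 (5R)-5-Ar-5-[(E)-1,2-dichloroethenyloxy]pentan-1-ol
Product: 12 (5R)-5-Ar-5-[(E)-1,2-dichloroethenyloxy]pentanal
Conditions: Dess–Martin periodinane, CH2Cl2, 0 °C → rt
Reagents that add atoms: none
Why: Dess–Martin oxidation of a primary alcohol to the aldehyde (C7) under conditions that the dichlorovinyl ether and the silyl ether tolerate.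

**Step 7**
Reactants: 12 (5R)-5-Ar-5-[(E)-1,2-dichloroethenyloxy]pentanal
Product: 13 (7R)-7-Ar-7-[(E)-1,2-dichloroethenyloxy]-2-methoxyhept-1-en-3-ol (both C3 epimers)
Conditions: CH2=CHOMe, t-BuLi, THF, −78 → 0 °C; then added slowly to 12, THF, −78 °C; H2O
Reagents that add atoms: 1-methoxyvinyllithium, [Li]C(=C)OC (made in the flask from methyl vinyl ether, C=COC, and t-BuLi)
Why: 1,2-Addition of an α-alkoxyvinyllithium (an acyl anion equivalent) to the aldehyde forms the C7–C5 bond; slow addition to the aldehyde at −78 °C keeps carbonyl addition ahead of deprotonation of the dichlorovinyl ether, and the uncontrolled carbinol centre is erased in step 9.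

**Step 8**
Reactants: 13 (7R)-7-Ar-7-[(E)-1,2-dichloroethenyloxy]-2-methoxyhept-1-en-3-ol; 14 prenyl bromide (1-bromo-3-methylbut-2-ene)
Product: 17 (7R)-7-Ar-2-methoxy-7-[(5-methylhex-4-en-1-yn-1-yl)oxy]hept-1-en-3-ol (both C3 epimers), via chloroalkynyl ether lithium alkoxide 15 (not isolated), via dilithiated alkoxyacetylide 16 (not isolated)
Conditions: n-BuLi (3.2 equiv), THF, −78 → −40 °C; then 14, DMPU, −78 → 0 °C; aq. NaHCO3; all later handling ≤ 25 °C
Reagents that add atoms: none
Why: Alkynyl ether synthesis from a 1,2-dichlorovinyl ether: after deprotonation of the hydroxyl, n-BuLi removes the vinylic hydrogen, chloride is lost to give 15, chlorine–lithium exchange gives acetylide 16, and this carbanion should be alkylated at the primary carbon of prenyl bromide much faster than the lithium alkoxide (as in C-alkylation of alkynol dianions), C7 being an alkoxide so that no electrophilic carbonyl meets n-BuLi.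

**Step 9**
Reactants: 17 (7R)-7-Ar-2-methoxy-7-[(5-methylhex-4-en-1-yn-1-yl)oxy]hept-1-en-3-ol
Product: 18 (7R)-7-Ar-2-methoxy-7-[(5-methylhex-4-en-1-yn-1-yl)oxy]hept-1-en-3-one
Conditions: activated MnO2, CH2Cl2, rt
Reagents that add atoms: none
Why: MnO2 oxidation of an allylic alcohol to the enone runs under neutral, acid-free conditions, which the enol ether and the alkynyl ether should survive.

**Step 10**
Reactants: 18 (7R)-7-Ar-2-methoxy-7-[(5-methylhex-4-en-1-yn-1-yl)oxy]hept-1-en-3-one
Product: 20 (7R)-7-Ar-4-diazo-2-methoxy-7-[(5-methylhex-4-en-1-yn-1-yl)oxy]hept-1-en-3-one, via 4-trifluoroacetyl ketone 19 (not isolated)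
Conditions: LiHMDS, THF, −78 °C; CF3CO2CH2CF3; pH 6 phosphate buffer; crude 19 then MsN3, Et3N, H2O (1 equiv), MeCN, 0 °C → rt
Reagents that add atoms: methanesulfonyl azide, CS(=O)(=O)N=[N+]=[N-]
Why: Detrifluoroacetylative diazo transfer: the ketone has a single enolisable position (C4a), its lithium enolate is trifluoroacetylated, and the resulting 1,3-diketone takes the diazo group from the sulfonyl azide with loss of the trifluoroacetyl group under mild base, a sequence suited to enones that do not tolerate direct diazo transfer.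

**Step 11**
Reactants: 20 (7R)-7-Ar-4-diazo-2-methoxy-7-[(5-methylhex-4-en-1-yn-1-yl)oxy]hept-1-en-3-one
Product: 24 (2R)-2-Ar-5-methoxy-8-(3-methylbut-2-enyl)-3,4-dihydro-2H-chromen-7-ol, via vinylketene 21 (not isolated), via cyclobutenone 22 (not isolated), via dienylketene 23 (not isolated)
Conditions: hν (medium-pressure Hg lamp, Pyrex filter), degassed ClCH2CH2Cl (0.005 M), 20 °C; then 80 °C
Reagents that add atoms: none
Why: Proposed new method: light expels N2 from 20 and the 1-methoxyvinyl group migrates (photochemical Wolff rearrangement) to give vinylketene 21 with C7 as the ketene carbonyl carbon and C4a as its α-carbon; the nucleophilic prenyl-bearing alkyne carbon C8 attacks C7 while the oxygen-bearing C8a bonds to C4a, a [2+2] cycloaddition giving cyclobutenone 22, which on warming opens by 4π electrocyclisation to dienylketene 23, closes C6–C7 and tautomerises to the C7 phenol. The closest known reaction type is the Danheiser benzannulation of photochemically generated vinylketenes with alkoxy- and siloxyalkynes, known between separate partners and in tethered form with ynamides, so the tethered alkynyl ether is the untested element. Ring C closes in the [2+2] as a six-membered ring through C4a–C8a, with the second alkyne carbon exocyclic and the four-atom tether C4–C3–C2–O1 joining the reacting termini; ring A closes by thermal 6π electrocyclisation of 23, in which the C4a=C8a double bond is held cis inside ring C. No stereocentre is created in 24: C2 is a spectator carried from 6, and the quaternary C4a of 22 becomes planar again on ring opening. The step needs one regiochemistry in the [2+2] (C7 to C8, C4a to C8a), which the polarisation of the alkynyl ether and the tether length both dictate, and it needs the ketene to be formed at 20 °C because the secondary benzylic alkynyl ether would not survive a thermal Wolff rearrangement; heating follows only after the alkyne has been consumed.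

**Step 12**
Reactants: 24 (2R)-2-Ar-5-methoxy-8-(3-methylbut-2-enyl)-3,4-dihydro-2H-chromen-7-ol
Product: 25 3-[(2R)-7-hydroxy-5-methoxy-8-(3-methylbut-2-enyl)-3,4-dihydro-2H-chromen-2-yl]-5-methoxyphenol
Conditions: TBAF, AcOH (1 equiv each), THF, 0 °C
Reagents that add atoms: none
Why: Fluoride cleavage of the aryl silyl ether, buffered with acetic acid so that the two phenols and the ortho-prenyl group of the product are not exposed to strong base.

**Compound list**

1 | 3-bromo-5-methoxyphenol | COc1cc(O)cc(Br)c1 | starting material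
2 | (3-bromo-5-methoxyphenoxy)triisopropylsilane | COc1cc(O[Si](C(C)C)(C(C)C)C(C)C)cc(Br)c1 | intermediate
3 | pent-4-enoyl chloride | C=CCCC(Cl)=O | starting material
4 | [3-methoxy-5-(triisopropylsilyloxy)phenyl]magnesium bromide (not isolated) | COc1cc(O[Si](C(C)C)(C(C)C)C(C)C)cc([Mg]Br)c1 | intermediate
5 | 1-[3-methoxy-5-(triisopropylsilyloxy)phenyl]pent-4-en-1-one | C=CCCC(=O)c1cc(OC)cc(O[Si](C(C)C)(C(C)C)C(C)C)c1 | intermediate
6 | (1R)-1-[3-methoxy-5-(triisopropylsilyloxy)phenyl]pent-4-en-1-ol | C=CCC[C@@H](O)c1cc(OC)cc(O[Si](C(C)C)(C(C)C)C(C)C)c1 | intermediate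
7 | trichloroethylene | ClC=C(Cl)Cl | starting material
8 | potassium (1R)-1-Ar-pent-4-en-1-olate (not isolated) | C=CCC[C@@H](O[K])c1cc(OC)cc(O[Si](C(C)C)(C(C)C)C(C)C)c1 | intermediate
9 | (1R)-1-Ar-1-[(E)-1,2-dichloroethenyloxy]pent-4-ene | C=CCC[C@@H](O/C(Cl)=C\Cl)c1cc(OC)cc(O[Si](C(C)C)(C(C)C)C(C)C)c1 | intermediate
10 | 9-[(5R)-5-Ar-5-((E)-1,2-dichloroethenyloxy)pentyl]-9-borabicyclo[3.3.1]nonane (not isolated) | C1CC2CCCC(C1)B2CCCC[C@@H](O/C(Cl)=C\Cl)c1cc(OC)cc(O[Si](C(C)C)(C(C)C)C(C)C)c1 | intermediate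
11 | (5R)-5-Ar-5-[(E)-1,2-dichloroethenyloxy]pentan-1-ol | OCCCC[C@@H](O/C(Cl)=C\Cl)c1cc(OC)cc(O[Si](C(C)C)(C(C)C)C(C)C)c1 | intermediate
12 | (5R)-5-Ar-5-[(E)-1,2-dichloroethenyloxy]pentanal | O=CCCC[C@@H](O/C(Cl)=C\Cl)c1cc(OC)cc(O[Si](C(C)C)(C(C)C)C(C)C)c1 | intermediate
13 | (7R)-7-Ar-7-[(E)-1,2-dichloroethenyloxy]-2-methoxyhept-1-en-3-ol (both C3 epimers) | C=C(OC)C(O)CCC[C@@H](O/C(Cl)=C\Cl)c1cc(OC)cc(O[Si](C(C)C)(C(C)C)C(C)C)c1 | intermediate
14 | prenyl bromide (1-bromo-3-methylbut-2-ene) | CC(C)=CCBr | starting material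
15 | lithium (7R)-7-Ar-7-(chloroethynyloxy)-2-methoxyhept-1-en-3-olate (not isolated) | C=C(OC)C(O[Li])CCC[C@@H](OC#CCl)c1cc(OC)cc(O[Si](C(C)C)(C(C)C)C(C)C)c1 | intermediate
16 | lithium (7R)-7-Ar-7-(lithioethynyloxy)-2-methoxyhept-1-en-3-olate (not isolated) | C=C(OC)C(O[Li])CCC[C@@H](OC#C[Li])c1cc(OC)cc(O[Si](C(C)C)(C(C)C)C(C)C)c1 | intermediate
17 | (7R)-7-Ar-2-methoxy-7-[(5-methylhex-4-en-1-yn-1-yl)oxy]hept-1-en-3-ol (both C3 epimers) | C=C(OC)C(O)CCC[C@@H](OC#CCC=C(C)C)c1cc(OC)cc(O[Si](C(C)C)(C(C)C)C(C)C)c1 | intermediate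
18 | (7R)-7-Ar-2-methoxy-7-[(5-methylhex-4-en-1-yn-1-yl)oxy]hept-1-en-3-one | C=C(OC)C(=O)CCC[C@@H](OC#CCC=C(C)C)c1cc(OC)cc(O[Si](C(C)C)(C(C)C)C(C)C)c1 | intermediate
19 | (7R)-7-Ar-2-methoxy-7-[(5-methylhex-4-en-1-yn-1-yl)oxy]-4-(trifluoroacetyl)hept-1-en-3-one (C4 epimers, not isolated) | C=C(OC)C(=O)C(C(=O)C(F)(F)F)CC[C@@H](OC#CCC=C(C)C)c1cc(OC)cc(O[Si](C(C)C)(C(C)C)C(C)C)c1 | intermediate
20 | (7R)-7-Ar-4-diazo-2-methoxy-7-[(5-methylhex-4-en-1-yn-1-yl)oxy]hept-1-en-3-one | C=C(OC)C(=O)C(=[N+]=[N-])CC[C@@H](OC#CCC=C(C)C)c1cc(OC)cc(O[Si](C(C)C)(C(C)C)C(C)C)c1 | intermediate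
21 | (5R)-5-Ar-2-(1-methoxyethenyl)-5-[(5-methylhex-4-en-1-yn-1-yl)oxy]pent-1-en-1-one (vinylketene, not isolated) | C=C(OC)C(=C=O)CC[C@@H](OC#CCC=C(C)C)c1cc(OC)cc(O[Si](C(C)C)(C(C)C)C(C)C)c1 | intermediate
22 | (3R)-3-Ar-6-(1-methoxyethenyl)-8-(3-methylbut-2-enyl)-2-oxabicyclo[4.2.0]oct-1(8)-en-7-one (C6 epimers, not isolated) | C=C(OC)C12CC[C@H](c3cc(OC)cc(O[Si](C(C)C)(C(C)C)C(C)C)c3)OC1=C(CC=C(C)C)C2=O | intermediate
23 | 2-[(2R)-2-Ar-5-(1-methoxyethenyl)-3,4-dihydro-2H-pyran-6-yl]-5-methylhexa-1,4-dien-1-one (dienylketene, not isolated) | C=C(OC)C1=C(C(CC=C(C)C)=C=O)O[C@@H](c2cc(OC)cc(O[Si](C(C)C)(C(C)C)C(C)C)c2)CC1 | intermediate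
24 | (2R)-5-methoxy-2-[3-methoxy-5-(triisopropylsilyloxy)phenyl]-8-(3-methylbut-2-enyl)-3,4-dihydro-2H-chromen-7-ol | COc1cc(O[Si](C(C)C)(C(C)C)C(C)C)cc([C@H]2CCc3c(OC)cc(O)c(CC=C(C)C)c3O2)c1 | intermediate
25 | 3-[(2R)-7-hydroxy-5-methoxy-8-(3-methylbut-2-enyl)-3,4-dihydro-2H-chromen-2-yl]-5-methoxyphenol | COc1cc(O)cc([C@H]2CCc3c(OC)cc(O)c(CC=C(C)C)c3O2)c1 | target

**Step count and risks**

Total step count: 12. Longest linear sequence: 12 steps (1 to 25).

Steps most likely to fail:

Step 11. The vinylketene may form without being captured by the tethered alkyne: it can close to a 2-alkyl-3-methoxycyclobutenone or dimerise, and the secondary benzylic alkynyl ether then fragments once heat is applied. The fallback uses known chemistry only, sets out from ketone 5 and comes back at target 25. Ring A is made by the same benzannulation between separate partners and ring C afterwards by Mitsunobu etherification.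
- Ketone 5 is reduced with the enantiomeric catalyst RuCl[(S,S)-TsDPEN](p-cymene) to (1S)-1-Ar-pent-4-en-1-ol F1, which is silylated (TBSCl, imidazole) to the tert-butyldimethylsilyl ether F2.
- 9-BBN and neutral H2O2 give the primary alcohol F3, Dess–Martin oxidation the aldehyde F4, 1-methoxyvinyllithium the carbinol F5, MnO2 the enone F6, and detrifluoroacetylative diazo transfer the diazo ketone F7.
- Prenyl bromide 14 and lithium acetylide–ethylenediamine complex in DMSO give 5-methylhex-4-en-1-yne F8. Its lithium acetylide is oxidised with lithium tert-butyl peroxide and silylated with TIPSOTf to the siloxyalkyne F9.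
- Irradiation of F7 with F9, then heating to 80 °C, should give the resorcinol monosilyl ether F10 with the regiochemistry of step 11 (C7 hydroxyl, C8 prenyl, C8a silyloxy, C4a side chain).
- TBAF removes the three silyl groups to give the tetraol F11. PPh3 and DIAD at high dilution close ring C through the C8a hydroxyl, the only phenol that can reach the benzylic carbon in a six-membered transition state; inversion turns the (S)-carbinol into (2R)-25.

Step 8. Alkylation of the aggregated dilithio species 16 may be slow or may take place at the tertiary end of prenyl bromide, and excess base may move the new skipped enyne into conjugation. The fallback sets out from 13 and comes back at 17, making the C–C bond by cross-coupling instead of SN2 alkylation. 13 is taken to 16 as before and quenched with Bu3SnCl to the alkynylstannane F12, which is handled without acid. A Stille reaction with prenyl bromide 14 (Pd2(dba)3, tri(2-furyl)phosphine, THF, rt) then gives 17: the zerovalent palladium catalyst forms the π-prenyl complex and the alkynyl group is delivered to its unsubstituted terminus.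

Step 10. The sulfonyl azide may add to the electron-rich alkyne in competition with diazo transfer, and the long contact time adds to the loss of the fragile alkynyl ether. The fallback sets out from 18 and comes back at 20 without any azide. LiHMDS followed by 2-(phenylsulfonyl)-3-phenyloxaziridine gives the α-hydroxy ketone F13, and Dess–Martin periodinane buffered with pyridine gives the 1,2-diketone F14. TsNHNH2 condenses at the less hindered, non-conjugated C4a carbonyl to give the monotosylhydrazone F15, and Et3N in CH2Cl2 expels p-toluenesulfinate (Bamford–Stevens-type fragmentation of an α-keto tosylhydrazone) to give 20.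

**Further compounds**

F1 | step 11 | (1S)-1-[3-methoxy-5-(triisopropylsilyloxy)phenyl]pent-4-en-1-ol | C=CCC[C@H](O)c1cc(OC)cc(O[Si](C(C)C)(C(C)C)C(C)C)c1
F2 | step 11 | tert-butyl{[(1S)-1-Ar-pent-4-en-1-yl]oxy}dimethylsilane | C=CCC[C@H](O[Si](C)(C)C(C)(C)C)c1cc(OC)cc(O[Si](C(C)C)(C(C)C)C(C)C)c1
F3 | step 11 | (5S)-5-Ar-5-(tert-butyldimethylsilyloxy)pentan-1-ol | OCCCC[C@H](O[Si](C)(C)C(C)(C)C)c1cc(OC)cc(O[Si](C(C)C)(C(C)C)C(C)C)c1
F4 | step 11 | (5S)-5-Ar-5-(tert-butyldimethylsilyloxy)pentanal | O=CCCC[C@H](O[Si](C)(C)C(C)(C)C)c1cc(OC)cc(O[Si](C(C)C)(C(C)C)C(C)C)c1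
F5 | step 11 | (7S)-7-Ar-7-(tert-butyldimethylsilyloxy)-2-methoxyhept-1-en-3-ol (both C3 epimers) | C=C(OC)C(O)CCC[C@H](O[Si](C)(C)C(C)(C)C)c1cc(OC)cc(O[Si](C(C)C)(C(C)C)C(C)C)c1
F6 | step 11 | (7S)-7-Ar-7-(tert-butyldimethylsilyloxy)-2-methoxyhept-1-en-3-one | C=C(OC)C(=O)CCC[C@H](O[Si](C)(C)C(C)(C)C)c1cc(OC)cc(O[Si](C(C)C)(C(C)C)C(C)C)c1
F7 | step 11 | (7S)-7-Ar-7-(tert-butyldimethylsilyloxy)-4-diazo-2-methoxyhept-1-en-3-one | C=C(OC)C(=O)C(=[N+]=[N-])CC[C@H](O[Si](C)(C)C(C)(C)C)c1cc(OC)cc(O[Si](C(C)C)(C(C)C)C(C)C)c1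
F8 | step 11 | 5-methylhex-4-en-1-yne | C#CCC=C(C)C
F9 | step 11 | triisopropyl[(5-methylhex-4-en-1-yn-1-yl)oxy]silane | CC(C)=CCC#CO[Si](C(C)C)(C(C)C)C(C)C
F10 | step 11 | 4-[(3S)-3-Ar-3-(tert-butyldimethylsilyloxy)propyl]-5-methoxy-2-(3-methylbut-2-enyl)-3-(triisopropylsilyloxy)phenol | COc1cc(O)c(CC=C(C)C)c(O[Si](C(C)C)(C(C)C)C(C)C)c1CC[C@H](O[Si](C)(C)C(C)(C)C)c1cc(OC)cc(O[Si](C(C)C)(C(C)C)C(C)C)c1
F11 | step 11 | 4-[(3S)-3-hydroxy-3-(3-hydroxy-5-methoxyphenyl)propyl]-5-methoxy-2-(3-methylbut-2-enyl)benzene-1,3-diol | COc1cc(O)c(CC=C(C)C)c(O)c1CC[C@H](O)c1cc(O)cc(OC)c1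
F12 | step 8 | (7R)-7-Ar-2-methoxy-7-{[(tributylstannyl)ethynyl]oxy}hept-1-en-3-ol (both C3 epimers) | C=C(OC)C(O)CCC[C@@H](OC#C[Sn](CCCC)(CCCC)CCCC)c1cc(OC)cc(O[Si](C(C)C)(C(C)C)C(C)C)c1
F13 | step 10 | (7R)-7-Ar-4-hydroxy-2-methoxy-7-[(5-methylhex-4-en-1-yn-1-yl)oxy]hept-1-en-3-one (C4 epimers) | C=C(OC)C(=O)C(O)CC[C@@H](OC#CCC=C(C)C)c1cc(OC)cc(O[Si](C(C)C)(C(C)C)C(C)C)c1
F14 | step 10 | (7R)-7-Ar-2-methoxy-7-[(5-methylhex-4-en-1-yn-1-yl)oxy]hept-1-ene-3,4-dione | C=C(OC)C(=O)C(=O)CC[C@@H](OC#CCC=C(C)C)c1cc(OC)cc(O[Si](C(C)C)(C(C)C)C(C)C)c1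
F15 | step 10 | 4-(p-toluenesulfonylhydrazone) of F14 | C=C(OC)C(=O)C(=NNS(=O)(=O)c1ccc(C)cc1)CC[C@@H](OC#CCC=C(C)C)c2cc(OC)cc(O[Si](C(C)C)(C(C)C)C(C)C)c2
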